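**Retrosynthetic overview**
1. Target ⇒ aryl acetate removal, hydroxyl-directed α-epoxidation of the cyclopentene, and C8 ester formation with Mitsunobu inversion ⇒ guai-3-ene-8α,10α-diol.
2. Diol ⇒ guaia-3,9-dien-8-one; C8 and C10 are both set by one hydroxyl-directed epoxidation / hydride opening on the 8α-allylic alcohol.
3. Key strategic step: the dienone comes from 14-norguaia-3,8-dien-10-one by alkylative 1,3-carbonyl transposition (MeLi, then oxoammonium salt). This places C7 next to the ketone, so a C7-epimer mixture converges and a racemic precursor can be used enantioconvergently.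
4. The nor-enone ⇒ racemic 4-isopropylcyclohepta-2,6-dienone by catalyst-controlled rhodium conjugate isopropenylation (sets C5), trans-allylation (sets C1) and ring-closing metathesis.
5. Ring order: seven-membered ring first (ring expansion and double dehydrogenation of 4-isopropylcyclohexanone), cyclopentene second, epoxide last.

Convention and assumption: bicyclic compounds carry guaiane numbering (C1/C5 ring fusion; C2–C4 in the five-membered ring with C15 on C4; C6–C10 in the seven-membered ring with isopropyl on C7 and C14 on C10); α is the face of H-1, β the face of H-5; isopropenylboronic acid pinacol ester and 4-acetoxybenzoic acid are taken as commercial.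

**Step 1**
Reactants: 1 4-isopropylcyclohexanone; 2 (trimethylsilyl)diazomethane
Product: 4 (±)-4-isopropylcycloheptan-1-one, via α-silyl ketone 3 (not isolated)
Conditions: Me3SiCHN2 (1.1 equiv), Sc(OTf)3 (5 mol %), toluene, 0 °C to rt; then 1 M HCl, THF, rt
Reagents that add atoms: (trimethylsilyl)diazomethane 2, C[Si](C)(C)C=[N+]=[N-]
Why: Lewis-acid-catalysed diazoalkane–carbonyl homologation (Tiffeneau–Demjanov-type 1,2-shift with loss of N2) inserts one carbon into a symmetrical ketone, so only one constitution can form, and protodesilylation of the α-silyl ketone gives the cycloheptanone as a racemate whose stereocentre is corrected in step 7.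

**Step 2**
Reactants: 4 (±)-4-isopropylcycloheptan-1-one
Product: 7 (±)-4-isopropylcyclohepta-2,6-dien-1-one, via 4-isopropylcyclohept-2-enone 5 (not isolated), via 5-isopropylcyclohept-2-enone 6 (not isolated)
Conditions: IBX (2.5 equiv), DMSO–fluorobenzene (1:2), 75 °C
Reagents that add atoms: none
Why: IBX dehydrogenation of ketones (enol oxidation by pentavalent iodine) run twice gives the cross-conjugated dienone, with the stoichiometry limited so that the third dehydrogenation to the tropone does not set in; no new stereocentre is formed.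

**Step 3**
Reactants: 7 (±)-4-isopropylcyclohepta-2,6-dien-1-one; 8 isopropenylboronic acid pinacol ester
Product: 9 (6S)-4-isopropyl-6-(prop-1-en-2-yl)cyclohept-2-en-1-one (about 1:1 mixture of C4 epimers)
Conditions: 8 (1.3 equiv), [RhCl(C2H4)2]2 (2.5 mol %), (S)-BINAP (5.5 mol %), KOH (0.5 equiv), dioxane–H2O (10:1), 30 °C
Reagents that add atoms: isopropenylboronic acid pinacol ester 8, CC(=C)B1OC(C)(C)C(C)(C)O1
Why: Hayashi–Miyaura rhodium-catalysed asymmetric conjugate addition puts the alkenyl group on the less hindered enone (the β-carbon remote from the isopropyl group) from the enone face dictated by (S)-BINAP in both enantiomers of 7 (the sense that gives (S)-3-substituted cycloheptanones), so C5 (guaiane numbering) is set absolutely while the isopropyl centre stays 1:1 until step 7.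

**Step 4**
Reactants: 9 (6S)-4-isopropyl-6-(prop-1-en-2-yl)cyclohept-2-en-1-one; 10 allyl bromide
Product: 12 (6S,7R)-7-allyl-4-isopropyl-6-(prop-1-en-2-yl)cyclohept-2-en-1-one as C4 epimers, via lithium dienolate 11 (not isolated)
Conditions: LiN(i-Pr)2 (1.1 equiv), THF, −78 °C; then 10, DMPU, −78 to −30 °C
Reagents that add atoms: allyl bromide 10, C=CCBr
Why: Kinetic enolisation can only take place at the CH2 next to the new stereocentre (the other α-carbon is vinylic), and the cross-conjugated dienolate is allylated anti to the neighbouring isopropenyl group (enolate alkylation with 1,2-trans induction), which sets C1 and the trans ring-fusion relationship.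

**Step 5**
Reactants: 12 (6S,7R)-7-allyl-4-isopropyl-6-(prop-1-en-2-yl)cyclohept-2-en-1-one
Product: 13 (1αH,5βH)-14-norguaia-3,8-dien-10-one (C7 epimers)
Conditions: second-generation Grubbs catalyst RuCl2(=CHPh)(PCy3)(H2IMes) (3 mol %), CH2Cl2, 40 °C
Reagents that add atoms: none
Why: Ring-closing metathesis of the allyl and isopropenyl groups closes the trisubstituted cyclopentene (C3=C4 carrying C15) as the trans-fused ring, the electron-poor endocyclic enone alkene does not take part, and no stereocentre is touched.

**Step 6**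
Reactants: 13 (1αH,5βH)-14-norguaia-3,8-dien-10-one; 14 methyllithium
Product: 15 (1αH,5βH)-guaia-3,8-dien-10-ol (C7 and C10 epimers)
Conditions: MeLi (1.3 equiv), Et2O, −78 °C; then H2O
Reagents that add atoms: methyllithium 14, [Li]C
Why: 1,2-Addition of the hard organolithium to the enone carbonyl brings in C14, and the configuration of the new carbinol is irrelevant because this carbon becomes sp2 in step 7.

**Step 7**
Reactants: 15 (1αH,5βH)-guaia-3,8-dien-10-ol
Product: 17 (1αH,5βH,7βH)-guaia-3,9-dien-8-one, via enone epimer mixture 16 (not isolated)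
Conditions: 4-acetamido-2,2,6,6-tetramethyl-1-oxopiperidinium tetrafluoroborate (1.5 equiv), MeCN, rt; then DBU (0.3 equiv), CH2Cl2, rt
Reagents that add atoms: none
Why: Oxidative 1,3-transposition of the tertiary allylic alcohol (Babler–Dauben-type alkylative enone transposition with an oxoammonium salt) moves the oxygen to C8 and makes C7 α to the ketone, so DBU equilibrates both C7 epimers to the more stable 7α-isopropyl isomer (pseudo-equatorial, cis-1,3 to the C5–C4 bond), which is what makes the racemic start enantioconvergent.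

**Step 8**
Reactants: 17 (1αH,5βH,7βH)-guaia-3,9-dien-8-one
Product: 18 (1αH,5βH,7βH)-guaia-3,9-dien-8α-ol
Conditions: LiBH(s-Bu)3 (1.2 equiv), THF, −78 °C; then H2O
Reagents that add atoms: none
Why: The bulky borohydride reduces the β,β-disubstituted enone in the 1,2 sense from the less hindered β-face (equatorial attack, as with 2-alkylcyclohexanones), giving the pseudo-axial 8α-alcohol cis to the isopropyl group.

**Step 9**
Reactants: 18 (1αH,5βH,7βH)-guaia-3,9-dien-8α-ol
Product: 19 (1αH,5βH,7βH)-9α,10α-epoxyguai-3-en-8α-ol
Conditions: VO(acac)2 (3 mol %), t-BuOOH (1.5 equiv), CH2Cl2, 0 °C to rt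
Reagents that add atoms: tert-butyl hydroperoxide, CC(C)(C)OO
Why: Vanadium-catalysed hydroxyl-directed epoxidation (Sharpless–Michaelson) delivers oxygen to the allylic C9=C10 alkene syn to the pseudo-axial 8α-OH, which fixes the C10–O bond on the α-face, while the remote cyclopentene alkene is not touched.

**Step 10**
Reactants: 19 (1αH,5βH,7βH)-9α,10α-epoxyguai-3-en-8α-ol
Product: 20 (1αH,5βH,7βH)-guai-3-ene-8α,10α-diol
Conditions: LiAlH4 (2 equiv), THF, 0 to 50 °C; then H2O
Reagents that add atoms: none
Why: Hydride opens the trisubstituted epoxide by SN2 attack at the secondary carbon C9, leaving the tertiary 10α-alcohol with C14 on the β-face, which is the C10 configuration of the target.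

**Step 11**
Reactants: 20 (1αH,5βH,7βH)-guai-3-ene-8α,10α-diol; 21 4-acetoxybenzoic acid
Product: 22 (1αH,5βH,7βH)-10α-hydroxyguai-3-en-8β-yl 4-acetoxybenzoate
Conditions: 21 (2 equiv), PPh3 (2 equiv), DIAD (2 equiv), toluene, 0 °C to rt
Reagents that add atoms: 4-acetoxybenzoic acid 21, CC(=O)Oc1ccc(cc1)C(O)=O
Why: Mitsunobu esterification installs the benzoate and inverts C8 in one operation (SN2 on the alkoxyphosphonium ion of the axial secondary alcohol, the favourable axial-to-equatorial direction), while the tertiary alcohol cannot be activated.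

**Step 12**
Reactants: 22 (1αH,5βH,7βH)-10α-hydroxyguai-3-en-8β-yl 4-acetoxybenzoate
Product: 23 (1αH,5βH,7βH)-3α,4α-epoxy-10α-hydroxyguaian-8β-yl 4-acetoxybenzoate
Conditions: VO(acac)2 (5 mol %), t-BuOOH (2 equiv), CH2Cl2, rt
Reagents that add atoms: tert-butyl hydroperoxide, CC(C)(C)OO
Why: The free 10α-OH is bishomoallylic to C3=C4 and directs the vanadium peroxide to the α-face of the cyclopentene (hydroxyl-directed epoxidation), overriding the steric preference for the β-face, and the resulting cis-epoxy alcohol cannot cyclise to an ether.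

**Step 13**
Reactants: 23 (1αH,5βH,7βH)-3α,4α-epoxy-10α-hydroxyguaian-8β-yl 4-acetoxybenzoate
Product: 24 (1αH,5βH,7βH)-3α,4α-epoxy-10α-hydroxyguaian-8β-yl 4-hydroxybenzoate (CNP0225095.2)
Conditions: K2CO3 (0.3 equiv), MeOH, 0 °C, 20 min
Reagents that add atoms: none
Why: Base-catalysed transesterification removes the aryl acetate far faster than the hindered alkyl benzoate (phenoxide leaving group, then deactivation of the benzoate as its phenoxide), and the epoxide, the tertiary alcohol and all stereocentres are untouched.

**Compound list**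
1 | 4-isopropylcyclohexanone | CC(C)C1CCC(=O)CC1 | starting material
2 | (trimethylsilyl)diazomethane | C[Si](C)(C)C=[N+]=[N-] | starting material
3 | 5-isopropyl-2-(trimethylsilyl)cycloheptan-1-one (stereoisomer mixture) | CC(C)C1CCC(=O)C([Si](C)(C)C)CC1 | intermediate (not isolated)
4 | (±)-4-isopropylcycloheptan-1-one | CC(C)C1CCCC(=O)CC1 | intermediate
5 | (±)-4-isopropylcyclohept-2-en-1-one | CC(C)C1C=CC(=O)CCC1 | intermediate (not isolated)
6 | (±)-5-isopropylcyclohept-2-en-1-one | CC(C)C1CC=CC(=O)CC1 | intermediate (not isolated)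
7 | (±)-4-isopropylcyclohepta-2,6-dien-1-one | CC(C)C1CC=CC(=O)C=C1 | intermediate
8 | isopropenylboronic acid pinacol ester | CC(=C)B1OC(C)(C)C(C)(C)O1 | starting material
9 | (6S)-4-isopropyl-6-(prop-1-en-2-yl)cyclohept-2-en-1-one, both C4 epimers | CC(C)C1C[C@H](C(C)=C)CC(=O)C=C1 | intermediate
10 | allyl bromide | C=CCBr | starting material
11 | lithium cross-conjugated dienolate of 9 | CC(C)C1C[C@H](C(C)=C)C=C([O-])C=C1.[Li+] | intermediate (not isolated)
12 | (6S,7R)-7-allyl-4-isopropyl-6-(prop-1-en-2-yl)cyclohept-2-en-1-one, both C4 epimers | CC(C)C1C[C@H](C(C)=C)[C@@H](CC=C)C(=O)C=C1 | intermediate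
13 | (1αH,5βH)-14-norguaia-3,8-dien-10-one, both C7 epimers | CC(C)C1C[C@H]2[C@@H](CC=C2C)C(=O)C=C1 | intermediate
14 | methyllithium | [Li]C | starting material
15 | (1αH,5βH)-guaia-3,8-dien-10-ol, C7 and C10 epimers | CC(C)C1C[C@H]2[C@@H](CC=C2C)C(C)(O)C=C1 | intermediate
16 | (1αH,5βH)-guaia-3,9-dien-8-one, both C7 epimers | CC(C)C1C[C@H]2[C@@H](CC=C2C)C(C)=CC1=O | intermediate (not isolated)
17 | (1αH,5βH,7βH)-guaia-3,9-dien-8-one | CC(C)[C@@H]1C[C@H]2[C@@H](CC=C2C)C(C)=CC1=O | intermediate
18 | (1αH,5βH,7βH)-guaia-3,9-dien-8α-ol | CC(C)[C@@H]1C[C@H]2[C@@H](CC=C2C)C(C)=C[C@@H]1O | intermediate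
19 | (1αH,5βH,7βH)-9α,10α-epoxyguai-3-en-8α-ol | CC(C)[C@@H]1C[C@H]2[C@@H](CC=C2C)[C@]3(C)O[C@@H]3[C@@H]1O | intermediate
20 | (1αH,5βH,7βH)-guai-3-ene-8α,10α-diol | CC(C)[C@@H]1C[C@H]2[C@@H](CC=C2C)[C@](C)(O)C[C@@H]1O | intermediate
21 | 4-acetoxybenzoic acid | CC(=O)Oc1ccc(cc1)C(O)=O | starting material
22 | (1αH,5βH,7βH)-10α-hydroxyguai-3-en-8β-yl 4-acetoxybenzoate | CC(C)[C@@H]1C[C@H]2[C@@H](CC=C2C)[C@](C)(O)C[C@H]1OC(=O)c1ccc(OC(C)=O)cc1 | intermediate
23 | (1αH,5βH,7βH)-3α,4α-epoxy-10α-hydroxyguaian-8β-yl 4-acetoxybenzoate | CC(C)[C@@H]1C[C@H]2[C@@H](C[C@H]3O[C@]32C)[C@](C)(O)C[C@H]1OC(=O)c1ccc(OC(C)=O)cc1 | intermediate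
24 | (1αH,5βH,7βH)-3α,4α-epoxy-10α-hydroxyguaian-8β-yl 4-hydroxybenzoate | CC(C)[C@@H]1C[C@H]2[C@@H](C[C@H]3O[C@]32C)[C@](C)(O)C[C@H]1OC(=O)c1ccc(O)cc1 | target

**Totals and risks**
Total step count: 13. Longest linear sequence: 13 steps (from 1; every other building block is commercial).

Step 3 is the first of the three steps most likely to fail. Transfer of a 1,1-disubstituted alkenyl group from boron to rhodium onto a racemic cross-conjugated dienone risks slow transmetallation, protodeboronation and double addition. The fallback leaves boron/rhodium chemistry and makes both C–C bonds of steps 3 and 4 in one copper-catalysed three-component coupling. Setting out from 7, isopropenyl(dimethyl)aluminium (from 2-bromopropene, t-BuLi and Me2AlCl) is added with Cu(O2CC4H3S) (monovalent copper thiophene-2-carboxylate, 5 mol %) and a chiral phosphoramidite in Et2O at −30 °C. The regiodefined dimethylaluminium dienolate F1 is allylated in the same flask with allyl iodide, trans to the new group, and this comes back to the route at 12.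

Step 11 is the second. The Mitsunobu inversion at a secondary alcohol flanked by the isopropyl-bearing carbon may give elimination to the C7=C8 alkene instead of the ester. The fallback inverts by oxidation and directed reduction, then acylates. Setting out from 20, Dess–Martin periodinane oxidises only the secondary alcohol to the β-hydroxy ketone F2. Me4NBH(OAc)3 in MeCN–AcOH (Evans–Saksena) binds to the 10α-OH and delivers hydride to the α-face of C8, giving the anti 8β,10α-diol F3. Acylation of the now equatorial secondary alcohol with 4-acetoxybenzoyl chloride (pyridine, DMAP) comes back to the route at 22.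

Step 12 is the third. Direction by a tertiary, bishomoallylic alcohol may be too weak, and the sterically preferred β-epoxide would then form. The fallback builds the epoxide through a bromohydrin, which places the oxygen on the more hindered face. Setting out from 22, the tertiary alcohol is capped (Me3SiOTf, 2,6-lutidine) as the trimethylsilyl ether F4 so that it cannot add to the alkene. N-Bromosuccinimide in aqueous THF forms the bromonium ion on the open β-face, and water opens it at the tertiary C4 from the α-face, giving the 3β-bromo-4α-hydroxy bromohydrin F5. K2CO3 in MeOH then closes the 3α,4α-epoxide by intramolecular SN2 displacement and removes the silyl ether and the aryl acetate in the same pot, which comes back to the route at the target 24.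

Further compounds
F1 | step 3 | dimethylaluminium cross-conjugated dienolate of (6S)-4-isopropyl-6-(prop-1-en-2-yl)cyclohept-2-en-1-one, both C4 epimers | CC(C)C1C[C@H](C(C)=C)C=C(O[Al](C)C)C=C1
F2 | step 11 | (1αH,5βH,7βH)-10α-hydroxyguai-3-en-8-one | CC(C)[C@@H]1C[C@H]2[C@@H](CC=C2C)[C@](C)(O)CC1=O
F3 | step 11 | (1αH,5βH,7βH)-guai-3-ene-8β,10α-diol | CC(C)[C@@H]1C[C@H]2[C@@H](CC=C2C)[C@](C)(O)C[C@H]1O
F4 | step 12 | (1αH,5βH,7βH)-10α-(trimethylsilyloxy)guai-3-en-8β-yl 4-acetoxybenzoate | CC(C)[C@@H]1C[C@H]2[C@@H](CC=C2C)[C@](C)(O[Si](C)(C)C)C[C@H]1OC(=O)c1ccc(OC(C)=O)cc1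
F5 | step 12 | (1αH,5βH,7βH)-3β-bromo-4α-hydroxy-10α-(trimethylsilyloxy)guaian-8β-yl 4-acetoxybenzoate | CC(C)[C@@H]1C[C@H]2[C@@H](C[C@H](Br)[C@@]2(C)O)[C@](C)(O[Si](C)(C)C)C[C@H]1OC(=O)c1ccc(OC(C)=O)cc1
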